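The route disconnects, last of all, the enol-ether bond O-2–C-3 of the dihydropyran ring (iridoid numbering), whose tetrasubstituted C-3 carries both the ring oxygen and the isovaleryl ketone. The cyclopentane stereotriad comes from (4aS,7S,7aR)-nepetalactone, whose pyran serves as a temporary ring: its lactol oxocarbenium ion fixes C-1 by convex-face C-arylation with 2-methoxy-5-methylchromone, and ozonolysis then excises the old C-3. An alkyne rebuilds C-3 with its side chain as an open-chain (Z)-α-iodoenone that keeps the free C-1 hydroxyl. The key step, a copper-catalysed intramolecular O-vinylation, exploits this captodative C-3=C-4 unit and closes the ring at its final oxidation level.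

Key step: step 8

Remark on the chemistry: (4aS,7S,7aR)-nepetalactone (cis,trans-nepetalactone of catnip oil) is taken as a purchasable starting material. Iridoid numbering (C-1, O-2, C-3, C-4, C-4a, C-5, C-6, C-7, C-7a) is kept for every intermediate, ring-opened ones included.

Step 1
Reactants: 1 (4aS,7S,7aR)-nepetalactone
Product: 2 (1R,4aS,7S,7aR)-nepetalactol
Conditions: i-Bu2AlH (1.1 equiv), CH2Cl2, −78 °C; aq. potassium sodium tartrate
Reagents that add atoms: none
Why: Partial reduction of the enol lactone with i-Bu2AlH should stop at the aluminium hemiacetal at −78 °C and give the lactol without touching C-4a, C-7 and C-7a; the anomeric centre is of no consequence because it is ionised in step 4.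

Step 2
Reactants: 3 1-(2-hydroxy-6-methylphenyl)ethan-1-one
Product: 5 5-methyl-2-(methylsulfanyl)-4H-chromen-4-one, via thiolate salt 4 (not isolated)
Conditions: KOt-Bu (3 equiv), CS2, THF, 0 °C → rt; then MeI, rt
Reagents that add atoms: carbon disulfide, S=C=S; iodomethane, CI
Why: Dithiocarboxylation of the ketone enolate and ring closure by the phenoxide with loss of hydrosulfide should give the chromene-2-thiolate, whose soft sulfur is then methylated (S-alkylation), which locks the 4-chromone tautomer.

Step 3
Reactants: 5 5-methyl-2-(methylsulfanyl)-4H-chromen-4-one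
Product: 7 2-methoxy-5-methyl-4H-chromen-4-one, via sulfone 6 (not isolated)
Conditions: mCPBA (2.2 equiv), CH2Cl2, 0 °C → rt; then NaOMe (excess), MeOH, 0 °C
Reagents that add atoms: sodium methoxide, [Na+].[O-]C
Why: Sulfide-to-sulfone oxidation followed by addition–elimination (vinylic nucleophilic substitution) of methoxide at C-2 of the chromone, where methanesulfinate leaves more readily than the ring phenoxide, should give the 2-methoxychromone without the regiochemical ambiguity of methylating a 4-hydroxycoumarin.

Step 4
Reactants: 2 (1R,4aS,7S,7aR)-nepetalactol; 7 2-methoxy-5-methyl-4H-chromen-4-one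
Product: 8 3-[(1R,4aS,7S,7aR)-4,7-dimethyl-1,4a,5,6,7,7a-hexahydrocyclopenta[c]pyran-1-yl]-2-methoxy-5-methyl-4H-chromen-4-one
Conditions: Me3SiOTf (1.2 equiv), 2,6-di-tert-butyl-4-methylpyridine, 4 Å MS, CH2Cl2, −78 → −40 °C; aq. NaHCO3
Reagents that add atoms: none
Why: Ionisation of the lactol by Me3SiOTf gives the cis-fused bicyclic oxocarbenium ion, which the push–pull C-3 of the 2-methoxychromone (a ketene-acetal-type carbon flanked by the ring oxygen and OMe) should attack in a Friedel–Crafts-type C-glycosylation from the convex face, anti to the C-7a–C-7 bond, which sets C-1 as R; the hindered pyridine keeps the enol ether unprotonated.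

Step 5
Reactants: 8 the C-1 chromonyl enol ether
Product: 10 3-{(R)-[(1R,2S,5S)-2-acetyl-5-methylcyclopentyl](hydroxy)methyl}-2-methoxy-5-methyl-4H-chromen-4-one, via keto formate 9 (not isolated)
Conditions: O3, CH2Cl2/MeOH, −78 °C (indicator end point); Me2S, −78 °C → rt; then K2CO3 (cat.), MeOH, 0 °C, brief
Reagents that add atoms: ozone, [O-][O+]=O
Why: Ozonolysis (Criegee mechanism) of the electron-rich trisubstituted enol ether, which should react far faster than the cross-conjugated chromone alkene, cleaves C-3=C-4 to the methyl ketone and the C-1 formate, and brief methanolysis frees the carbinol without breaking the C-1–O bond, so C-1 is retained; the product should rest largely as its cis-fused five-membered hemiketal, which shields C-4a from epimerisation.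

Step 6
Reactants: 10 the hydroxy methyl ketone; 11 4-methylpent-1-yne
Product: 12 3-{(R)-hydroxy[(1R,2S,5S)-2-(2-hydroxy-6-methylhept-3-yn-2-yl)-5-methylcyclopentyl]methyl}-2-methoxy-5-methyl-4H-chromen-4-one
Conditions: 11 (3 equiv), n-BuLi, THF, −78 °C; CeCl3, −78 °C; then 10, −78 → −30 °C; aq. NH4Cl
Reagents that add atoms: none
Why: 1,2-Addition of the weakly basic cerium acetylide to the methyl ketone (the first equivalent deprotonates the hydroxyl and opens the hemiketal) should outpace enolisation at C-4a and attack on the vinylogous carbonate of the chromone; the new carbinol centre C-4 forms as a mixture that is erased in step 7.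

Step 7
Reactants: 12 the propargylic diol
Product: 13 3-{(R)-hydroxy[(1R,2S,5S)-2-[(2Z)-3-iodo-6-methyl-4-oxohept-2-en-2-yl]-5-methylcyclopentyl]methyl}-2-methoxy-5-methyl-4H-chromen-4-one
Conditions: (Ph3P)AuNTf2 (2 mol %), MoO2(acac)2 (2 mol %), Ph3PO (4 mol %), NIS (1.2 equiv), CH2Cl2, rt
Reagents that add atoms: N-iodosuccinimide, O=C1CCC(=O)N1I
Why: Molybdenum-catalysed 1,3-hydroxyl transposition of the tertiary propargylic alcohol (Meyer–Schuster rearrangement) with monovalent-gold activation and interception of the allenolate-type intermediate by NIS at C-3 should give the α-iodoenone directly; the new element is the alkene geometry, for which the Z isomer (acyl cis to methyl, iodine cis to the bulky C-4a branch) is expected to be favoured.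

Step 8
Reactants: 13 the (Z)-α-iodoenone
Product: 14 3-[(1R,4aS,7S,7aR)-4,7-dimethyl-3-(3-methylbutanoyl)-1,4a,5,6,7,7a-hexahydrocyclopenta[c]pyran-1-yl]-2-methoxy-5-methyl-4H-chromen-4-one (CNP0144992.1)
Conditions: CuI (10 mol %), 1,10-phenanthroline (20 mol %), Cs2CO3 (2 equiv), toluene, 80 °C
Reagents that add atoms: none
Why: Cs2CO3 deprotonates the C-1 hydroxyl and the resulting alkoxide binds monovalent copper (phenanthroline-ligated), which activates the C-3–I bond of the α-iodoenone (oxidative addition or halogen-atom transfer) and forms the O-2–C-3 bond by reductive elimination, the base taking up HI. The closest known reaction type is the copper-catalysed Ullmann-type O-vinylation of vinyl iodides with aliphatic alcohols, in its intramolecular form that gives cyclic enol ethers. The dihydropyran ring closes by vinylic substitution at C-3 with the C-3=C-4 bond endocyclic and the C-3–I bond exocyclic, so the enol ether, the tetrasubstituted alkene and the conjugated ketone appear at once in their final oxidation state. No stereocentre is created and C-1, C-4a, C-7 and C-7a are kept, because no bond to them is broken and the carbonate base should be too weak to deprotonate the γ-position C-4a. The step needs C–O coupling at C-3 in preference to 5-exo oxa-Michael addition at C-4 and it needs the Z isomer: the Michael adduct should be a reversible resting state that reopens by E1cB and thereby also equilibrates any E isomer, whereas the reductive elimination is irreversible, and the cis ring fusion holds the C-1 alkoxide within reach of C-3.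

Compound list
1 | (4aS,7S,7aR)-nepetalactone | O=C1OC=C(C)[C@H]2CC[C@H](C)[C@H]21 | starting material
2 | (1R,4aS,7S,7aR)-nepetalactol (4,7-dimethyl-1,4a,5,6,7,7a-hexahydrocyclopenta[c]pyran-1-ol) | O[C@@H]1OC=C(C)[C@H]2CC[C@H](C)[C@H]21 | intermediate
3 | 1-(2-hydroxy-6-methylphenyl)ethan-1-one | CC(=O)c1c(C)cccc1O | starting material
4 | potassium 5-methyl-4-oxo-4H-chromene-2-thiolate | Cc1cccc2oc([S-])cc(=O)c12.[K+] | intermediate
5 | 5-methyl-2-(methylsulfanyl)-4H-chromen-4-one | CSc1cc(=O)c2c(C)cccc2o1 | intermediate
6 | 5-methyl-2-(methylsulfonyl)-4H-chromen-4-one | CS(=O)(=O)c1cc(=O)c2c(C)cccc2o1 | intermediate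
7 | 2-methoxy-5-methyl-4H-chromen-4-one | COc1cc(=O)c2c(C)cccc2o1 | intermediate
8 | 3-[(1R,4aS,7S,7aR)-4,7-dimethyl-1,4a,5,6,7,7a-hexahydrocyclopenta[c]pyran-1-yl]-2-methoxy-5-methyl-4H-chromen-4-one | COc1oc2cccc(C)c2c(=O)c1[C@@H]1OC=C(C)[C@H]2CC[C@H](C)[C@H]21 | intermediate
9 | (R)-[(1R,2S,5S)-2-acetyl-5-methylcyclopentyl](2-methoxy-5-methyl-4-oxo-4H-chromen-3-yl)methyl formate | COc1oc2cccc(C)c2c(=O)c1[C@H](OC=O)[C@@H]1[C@@H](C)CC[C@@H]1C(C)=O | intermediate
10 | 3-{(R)-[(1R,2S,5S)-2-acetyl-5-methylcyclopentyl](hydroxy)methyl}-2-methoxy-5-methyl-4H-chromen-4-one (in equilibrium with its cyclic hemiketal) | COc1oc2cccc(C)c2c(=O)c1[C@H](O)[C@@H]1[C@@H](C)CC[C@@H]1C(C)=O | intermediate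
11 | 4-methylpent-1-yne | C#CCC(C)C | starting material
12 | 3-{(R)-hydroxy[(1R,2S,5S)-2-(2-hydroxy-6-methylhept-3-yn-2-yl)-5-methylcyclopentyl]methyl}-2-methoxy-5-methyl-4H-chromen-4-one (both epimers at the tertiary carbinol) | COc1oc2cccc(C)c2c(=O)c1[C@H](O)[C@@H]1[C@@H](C)CC[C@@H]1C(C)(O)C#CCC(C)C | intermediate
13 | 3-{(R)-hydroxy[(1R,2S,5S)-2-[(2Z)-3-iodo-6-methyl-4-oxohept-2-en-2-yl]-5-methylcyclopentyl]methyl}-2-methoxy-5-methyl-4H-chromen-4-one | COc1oc2cccc(C)c2c(=O)c1[C@H](O)[C@@H]1[C@@H](C)CC[C@@H]1/C(C)=C(\I)C(=O)CC(C)C | intermediate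
14 | 3-[(1R,4aS,7S,7aR)-4,7-dimethyl-3-(3-methylbutanoyl)-1,4a,5,6,7,7a-hexahydrocyclopenta[c]pyran-1-yl]-2-methoxy-5-methyl-4H-chromen-4-one | COc1oc2cccc(C)c2c(=O)c1[C@@H]1OC(C(=O)CC(C)C)=C(C)[C@H]2CC[C@H](C)[C@H]21 | target

Total step count: 8. Longest linear sequence: 7 steps (from 3 through steps 2, 3, 4, 5, 6, 7, 8; 6 steps from 1).

Steps most likely to fail

1. Step 8 (key step). The alkoxide may rest as the 5-exo oxa-Michael adduct at C-4, or the vinyl iodide may be reduced (protodeiodination) faster than C–O reductive elimination; slow E-to-Z equilibration would strand part of the material. The fallback replaces the cross-coupling by an epoxide opening; it sets out from 12 and comes back at 14. The gold/molybdenum catalyst pair of step 7, used without NIS, should give the Meyer–Schuster enone F1. Nucleophilic epoxidation with t-BuOOH and DBU should give the α,β-epoxy ketone F2. With Cs2CO3 in MeCN the C-1 alkoxide should open the epoxide at C-3, the carbon α to the ketone (C-4 is tertiary and closed to SN2), and E1cB loss of water from the β-hydroxy ketone should give 14, whatever the alkene geometry of F1.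

2. Step 7. The free C-1 hydroxyl may add to the gold-activated alkyne (6-exo-dig hydroalkoxylation or iodoetherification) before the 1,3-transposition, the Lewis acids may ionise the chromone-stabilised C-1 position, and the geometry of the iodoalkene may come out poorly controlled. The fallback avoids the alkyne and the alkene geometry altogether; it sets out from 9 (isolated for this purpose after the Me2S work-up of step 5) and comes back at 14. Dibromoolefination of the methyl ketone with CBr4 and PPh3 should give the gem-dibromoalkene formate F3, and brief methanolysis (K2CO3, MeOH) the hydroxy gem-dibromoalkene F4. Intramolecular copper-catalysed O-vinylation (CuI, 1,10-phenanthroline, Cs2CO3), for which one bromine is always cis to the tether, should close the ring to the 3-bromo enol ether F5. Carbonylative Suzuki–Miyaura coupling (Pd(PPh3)4 as zerovalent palladium, CO at 1 atm, B-isobutyl-9-borabicyclo[3.3.1]nonane, K3PO4) should then install the isovaleryl ketone and give 14.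

3. Step 4. The neutral 2-methoxychromone may be too weak a nucleophile, so that the oxocarbenium ion is consumed by self-condensation through its enol ether, by reversible O-alkylation of the chromone carbonyl, or by loss of H-7a after re-ionisation at C-1. The fallback uses the far more nucleophilic 4-hydroxycoumarin and methylates afterwards; it sets out from 3 and 2 and comes back at 8. Acylation–cyclisation of 3 with diethyl carbonate and NaH should give 4-hydroxy-5-methylcoumarin F6. Acid-catalysed C-glycosylation of lactol 2 (Sc(OTf)3, CH2Cl2) should give the 4-hydroxycoumarin C-glycoside F7 with the same convex-face selectivity. O-methylation with Me3SiCHN2 in MeOH/toluene should give 8, the isomeric 4-methoxycoumarin being removed by chromatography.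

Further compounds
F1 | step 8 | 3-{(R)-hydroxy[(1R,2S,5S)-5-methyl-2-(6-methyl-4-oxohept-2-en-2-yl)cyclopentyl]methyl}-2-methoxy-5-methyl-4H-chromen-4-one (E and Z) | COc1oc2cccc(C)c2c(=O)c1[C@H](O)[C@@H]1[C@@H](C)CC[C@@H]1C(C)=CC(=O)CC(C)C
F2 | step 8 | 3-{(R)-hydroxy[(1R,2S,5S)-5-methyl-2-[2-methyl-3-(3-methylbutanoyl)oxiran-2-yl]cyclopentyl]methyl}-2-methoxy-5-methyl-4H-chromen-4-one (epoxide diastereomers) | COc1oc2cccc(C)c2c(=O)c1[C@H](O)[C@@H]1[C@@H](C)CC[C@@H]1C3(C)OC3C(=O)CC(C)C
F3 | step 7 | (R)-[(1R,2S,5S)-2-(1,1-dibromoprop-1-en-2-yl)-5-methylcyclopentyl](2-methoxy-5-methyl-4-oxo-4H-chromen-3-yl)methyl formate | COc1oc2cccc(C)c2c(=O)c1[C@H](OC=O)[C@@H]1[C@@H](C)CC[C@@H]1C(C)=C(Br)Br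
F4 | step 7 | 3-{(R)-[(1R,2S,5S)-2-(1,1-dibromoprop-1-en-2-yl)-5-methylcyclopentyl](hydroxy)methyl}-2-methoxy-5-methyl-4H-chromen-4-one | COc1oc2cccc(C)c2c(=O)c1[C@H](O)[C@@H]1[C@@H](C)CC[C@@H]1C(C)=C(Br)Br
F5 | step 7 | 3-[(1R,4aS,7S,7aR)-3-bromo-4,7-dimethyl-1,4a,5,6,7,7a-hexahydrocyclopenta[c]pyran-1-yl]-2-methoxy-5-methyl-4H-chromen-4-one | COc1oc2cccc(C)c2c(=O)c1[C@@H]1OC(Br)=C(C)[C@H]2CC[C@H](C)[C@H]21
F6 | step 4 | 4-hydroxy-5-methyl-2H-chromen-2-one | Cc1cccc2oc(=O)cc(O)c12
F7 | step 4 | 3-[(1R,4aS,7S,7aR)-4,7-dimethyl-1,4a,5,6,7,7a-hexahydrocyclopenta[c]pyran-1-yl]-4-hydroxy-5-methyl-2H-chromen-2-one | Cc1cccc2oc(=O)c(c(O)c12)[C@@H]1OC=C(C)[C@H]2CC[C@H](C)[C@H]21
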